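(The earlier runs and the new flask come from a simulation for substances that don't exist; noise was put on by code.)

Late in the beta run, at 5.00 h, E stands at 3.4% of the J charged beside X at 9.3%, a ratio of 0.366. How fast X ripens into E in the other flasks is what we reckon from this.

in all of them: J 0.40 M

| run | Z | temperature | remark | time |
|---|---|---|---|---|
| eta | 0.24 M | −30 °C | run made earlier |  |
| beta | 0.36 M | 0 °C | run made earlier |  |
| ochre | 0.480 M | 25 °C |  | 2.0 h |
| grey | 0.480 M |  | at −25 °C until 25 min, from then on at 25 °C | 2.0 h |
| amber | 0.480 M | 0 °C |  | 2.0 h |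
| blue | 0.480 M | −25 °C |  | 2.0 h |

- eta (time / h: X / %, E / %): 1.33: 0.8, 0.2; 4.00: 0.2, 0; 6.00: 0, 0; 10.0: 0.4, 0; 15.0: 1.1, 0; 20.0: 0.7, 0.2; 25.0: 0.5, 0.4
- beta (time / h: X / %, E / %): 0.250: 0, 0.3; 0.833: 0.3, 0; 1.33: 1.6, 0; 2.50: 4.7, 1.3; 3.00: 5.8, 1.4; 5.00: 9.3, 3.4

(scatter of a reading: 0.5 percentage points)

* which flask leads in share of X in all that became X or E or G ("all alike" within 1.5 percentage points) (ochre / grey / amber / blue / all alike)
* share of X in all that became X or E or G, ochre
* share of X in all that became X or E or G, grey
* share of X in all that became X or E or G, amber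
* share of X in all that became X or E or G, blue

- solid, in amounts per volume of the solution: Z
- what was read earlier has a scatter of 0.5 percentage points, one standard deviation
- candidate steps: Z <-> D; D + X -> G; D + Q -> X; 2 D -> L; X <-> E; J -> Q
- at the start none of Z is in solution

X climbs roughly in a line from about 0.833 h, so the X standing at the end of beta has a mean age of 2.08 h. Ratio over age gives a first constant of 0.175 h⁻¹. Amber, at the same temperature and with the same lag assumed, though with more Z, has a mean age of 0.584 h, so we expect E/X of 0.102.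

The weak link is the straight line. We go round once more and put the readings themselves in its place: the area under X from the lag onward is 0.219 h in fractions of the charge. This gives the ripening constant, the E made per hour per unit of X standing, 0.155 h⁻¹. Amber's E/X becomes 0.0907, and its share of X, with G uncounted, 91.7%.

For temperature we lend X→E the barrier of the rise of X, an assumption. Beta rises 0.0210 h⁻¹ and eta 2.00 × 10⁻⁴ h⁻¹, though that eta reading is about one scatter and the two runs differ in Z as well as in temperature. So the barrier, 85.6 kJ mol⁻¹, is rough. Constant times age, at the same age, gives 0.00203 for blue and 2.14 for ochre. Blue's figure is below one, so we expect kinetic control there, and we name blue the leader. Ochre's figure is above one, so we expect the line to fail in ochre and E/X to go towards a balance that we cannot read from these runs: thermodynamic control. Grey, warm for 1.58 h against 25 min cold, we place beside ochre.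

The forecast says blue leads, with ochre 40%, grey 44%, amber 78% and blue 96%, and on one point states: “G was never measured, so its contribution is a guess”. Its amber stands below our G-free 91.7%.

The flasks give blue as leader, with ochre 34.9%, grey 36.2%, amber 79.0% and blue 97.8%.

    Z ⇌ D, rate k1*(cs1 - [D]) while solid is left; crystals form when [D] > cs1 (solubility = 0.200 M, k = 3.30 × 10⁻⁴ s⁻¹)
    D + X → G (k = 0.00272 L mol⁻¹ s⁻¹, Ea = 47.0 kJ mol⁻¹)
    D + Q → X (k = 0.00229 L mol⁻¹ s⁻¹, Ea = 54.0 kJ mol⁻¹)
    2 D → L (k = 7.75 × 10⁻⁴ L mol⁻¹ s⁻¹, Ea = 65.0 kJ mol⁻¹)
    X ⇌ E (K = 1.40, k = 9.96 × 10⁻⁴ s⁻¹, Ea = 86.0 kJ mol⁻¹, ΔH = −3.00 kJ mol⁻¹)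
    J → Q (k = 0.00110 s⁻¹, Ea = 90.0 kJ mol⁻¹)
    (constants at 25 °C)

Amber's E/X comes out at 0.0939 against our 0.0907, while amber's G, at 0.506%, exceeds its E at 0.276%. The neighbour, blue repeated at −10 °C, takes the same reckoning: 0.155 h⁻¹ carried down the barrier gives 0.0371 h⁻¹, and at amber's age E/X of 0.0217. That flask holds X at 0.367% and E at 0.00775%, a ratio of 0.0211, with G at 0.0281% and a share of X of 91.1%.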